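**Retrosynthetic overview**

1. Numbering used throughout: C1 (OAc), C2=C3 (C3 carries C7H2OBz), C4 (OH), C5 (OBz), C6 (OH). The strategy rests on this feature: ring C1–C6 with C7 and the para-related oxygens on C1 and C4 is the skeleton of a 2-(hydroxymethyl)hydroquinone, and the two remaining oxygens form a cis-diol on C5/C6 on the ring face opposite O4.
2. Key disconnection: the C5–O and C6–O bonds, made together by OsO4/NMO dihydroxylation of the C5=C6 alkene of a C4-silyloxy cyclohexa-2,5-dienone dimethyl ketal (ketal carbon C1), anti to the silyloxy group.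
3. Before it: 2-hydroxy-5-methoxybenzaldehyde → benzylic alcohol → PhI(OAc)2/MeOH quinone monoketal → C7 benzoate → Corey–Bakshi–Shibata reduction at C4 → silyl ether.
4. After it: ketal hydrolysis → hydroxyl-directed reduction of the C1 ketone → C5/C6 cyclic orthobenzoate with C1 acetylation → orthoester opening that leaves the benzoate on O5 → desilylation.
5. Ring order: no ring is closed at any stage; the only ring is the benzene ring of the starting aldehyde, dearomatised in step 2.

Key step: step 6

Remarks on the chemistry: "upper face" means the face of O5/O6 and "lower face" that of O4/O1. The orthoester carbon of 12 and 13 forms as a mixture of epimers; this is assumed to be of no consequence because that centre is destroyed in step 10.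

**Route**

Step 1
Reactants: 1 2-hydroxy-5-methoxybenzaldehyde
Product: 2 2-(hydroxymethyl)-4-methoxyphenol
Conditions: NaBH4, MeOH, 0 °C; aq. NH4Cl work-up
Reagents that add atoms: none
Why: Borohydride reduction of the aryl aldehyde (carbonyl 1,2-reduction) gives the benzylic alcohol C7–OH and does not touch the phenol or the aryl methyl ether.

Step 2
Reactants: 2 2-(hydroxymethyl)-4-methoxyphenol
Product: 3 2-(hydroxymethyl)-4,4-dimethoxycyclohexa-2,5-dien-1-one
Conditions: PhI(OAc)2 (1.05 equiv), MeOH, 0 °C; NaHCO3 work-up
Reagents that add atoms: methanol, CO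
Why: Oxidative dearomatisation of a para-methoxyphenol with the trivalent iodine reagent in methanol is the standard route to para-quinone monoketals, methanol adding para to the phenol oxygen so that the phenol carbon becomes the C4 ketone and the anisole carbon the C1 dimethyl ketal.

Step 3
Reactants: 3 2-(hydroxymethyl)-4,4-dimethoxycyclohexa-2,5-dien-1-one; 4 benzoyl chloride
Product: 5 (3,3-dimethoxy-6-oxocyclohexa-1,4-dien-1-yl)methyl benzoate
Conditions: BzCl (1.2 equiv), pyridine, DMAP (5 mol%), CH2Cl2, 0 °C
Reagents that add atoms: benzoyl chloride (4), O=C(Cl)c1ccccc1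
Why: DMAP-catalysed O-acylation of the only hydroxyl group (the primary allylic C7–OH) with the acid chloride is unambiguous here, whereas on phenol 2 the phenolic oxygen would compete and an ortho-hydroxybenzyl ester could collapse to an ortho-quinone methide.

Step 4
Reactants: 5 (3,3-dimethoxy-6-oxocyclohexa-1,4-dien-1-yl)methyl benzoate
Product: 6 [(6R)-6-hydroxy-3,3-dimethoxycyclohexa-1,4-dien-1-yl]methyl benzoate
Conditions: (S)-Me-CBS oxazaborolidine [(3aS)-1-methyl-3,3-diphenyltetrahydro-1H,3H-pyrrolo[1,2-c][1,3,2]oxazaborole] (0.2 equiv), catecholborane (1.5 equiv), toluene, −78 °C; MeOH quench, aq. NaOH/NaHCO3 wash; Et3N-deactivated silica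
Reagents that add atoms: none
Why: Corey–Bakshi–Shibata reduction of the cross-conjugated C4 ketone, in which the C3 flank carrying C7H2OBz should act as the large group and the unsubstituted C5 vinyl flank as the small one (as the alpha-substituted flank does in 2-substituted cyclohexenones), so that the (S)-catalyst delivers hydride to the face giving the (R)-carbinol, while the cold protocol and basic work-up spare the acid-labile dienol ketal.

Step 5
Reactants: 6 [(6R)-6-hydroxy-3,3-dimethoxycyclohexa-1,4-dien-1-yl]methyl benzoate
Product: 7 [(6R)-6-[(tert-butyldimethylsilyl)oxy]-3,3-dimethoxycyclohexa-1,4-dien-1-yl]methyl benzoate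
Conditions: TBSCl (1.3 equiv), imidazole (2.5 equiv), DMF, 0 °C → rt
Reagents that add atoms: tert-butyldimethylsilyl chloride, CC(C)(C)[Si](C)(C)Cl
Why: Imidazole-buffered silylation of the secondary allylic alcohol is routine, does not touch the C4 stereocentre, and keeps the medium basic, as the dienol ketal (which aromatises by loss of methanol under acid) requires.

Step 6
Reactants: 7 [(6R)-6-[(tert-butyldimethylsilyl)oxy]-3,3-dimethoxycyclohexa-1,4-dien-1-yl]methyl benzoate
Product: 9 [(4R,5S,6S)-6-[(tert-butyldimethylsilyl)oxy]-4,5-dihydroxy-3,3-dimethoxycyclohex-1-en-1-yl]methyl benzoate, via cyclic osmate ester 8 (not isolated)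
Conditions: OsO4 (5 mol%), NMO (1.1 equiv), NaHCO3 (1 equiv), acetone/H2O (8:1), 0 °C → rt; aq. Na2SO3 quench
Reagents that add atoms: osmium tetroxide, O=[Os](=O)(=O)=O; N-methylmorpholine N-oxide, C[N+]1([O-])CCOCC1; water, O
Why: Osmium tetroxide adds across C5=C6 in a concerted, suprafacial [3+2] cycloaddition to give the cyclic glycolate ester 8 of hexavalent osmium, which water hydrolyses while NMO returns the metal to the octavalent state, so both new C–O bonds form on one face and no ring is closed (the carbocycle is already in place). The closest known reaction type is the Upjohn dihydroxylation of cyclic allylic silyl ethers, which follows the empirical rule of attack anti to the allylic oxygen. The two new stereocentres C5 and C6 are set together by the C4 stereocentre: the tert-butyldimethylsilyloxy group blocks the lower face of the nearly flat cyclohexa-1,4-diene, the reagent adds from the upper face, and O5/O6 end up cis to each other and trans to O4, while the other allylic carbon, C1, carries two identical methoxy groups and exerts no facial bias. The step needs this face selectivity and also site selectivity for C5=C6 over C2=C3, which should follow because C2=C3 is trisubstituted, flanked by the quaternary ketal carbon and the silyloxy carbon, and inductively deactivated by the allylic benzoate, and because NMO is limited to 1.1 equivalents so that a second dihydroxylation is starved. The bicarbonate buffer and the sulfite quench keep the medium non-acidic so that the dienol ketal cannot lose methanol and aromatise before the C5=C6 alkene is consumed.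

Step 7
Reactants: 9 [(4R,5S,6S)-6-[(tert-butyldimethylsilyl)oxy]-4,5-dihydroxy-3,3-dimethoxycyclohex-1-en-1-yl]methyl benzoate
Product: 10 [(4R,5S,6S)-6-[(tert-butyldimethylsilyl)oxy]-4,5-dihydroxy-3-oxocyclohex-1-en-1-yl]methyl benzoate
Conditions: oxalic acid (0.5 M aq.), THF, 0 °C → rt
Reagents that add atoms: water, O
Why: Mild acid-catalysed hydrolysis of the allylic dimethyl ketal, now free of the aromatisation pathway because C5=C6 is saturated, unmasks the C1 ketone as the enone, while aqueous oxalic acid at or below room temperature is too weak to cleave the secondary TBS ether or the benzoate or to epimerise the alpha-hydroxy centre C6.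

Step 8
Reactants: 10 [(4R,5S,6S)-6-[(tert-butyldimethylsilyl)oxy]-4,5-dihydroxy-3-oxocyclohex-1-en-1-yl]methyl benzoate
Product: 11 [(3R,4S,5S,6S)-6-[(tert-butyldimethylsilyl)oxy]-3,4,5-trihydroxycyclohex-1-en-1-yl]methyl benzoate
Conditions: Me4NBH(OAc)3 (4 equiv), MeCN/AcOH (1:1), −30 → 0 °C
Reagents that add atoms: none
Why: Hydroxyl-directed reduction with the triacetoxyborohydride (Evans–Saksena type): the C6 and C5 hydroxyls, both on the upper face, bind boron and deliver hydride intramolecularly to the upper face of the C1 carbonyl in a 1,2-sense, so the new C1 hydroxyl points down, trans to O6 and 1,3-anti to O5, while the acidic medium forestalls beta-elimination and silyl or acyl migration.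

Step 9
Reactants: 11 [(3R,4S,5S,6S)-6-[(tert-butyldimethylsilyl)oxy]-3,4,5-trihydroxycyclohex-1-en-1-yl]methyl benzoate
Product: 13 C1-acetate of the C5/C6 cyclic methyl orthobenzoate of triol 11, via C1-hydroxy cyclic orthobenzoate 12 (not isolated)
Conditions: PhC(OMe)3 (1.2 equiv), CSA (5 mol%), CH2Cl2, rt, then concentrate; Et3N, Ac2O, DMAP (10 mol%), CH2Cl2, 0 °C → rt
Reagents that add atoms: trimethyl orthobenzoate, COC(OC)(OC)c1ccccc1; acetic anhydride, CC(=O)OC(C)=O
Why: Acid-catalysed orthoester exchange engages the only cis-vicinal diol (O5/O6) as a cis-fused five-membered cyclic orthobenzoate, which leaves the allylic C1 hydroxyl as the single free hydroxyl for a DMAP-catalysed acetylation that is therefore unambiguous, and at the same time stores on O5/O6 the benzoyl group needed in the next step.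

Step 10
Reactants: 13 C1-acetate of the C5/C6 cyclic methyl orthobenzoate
Product: 14 [(3R,4S,5S,6S)-3-(acetyloxy)-5-(benzoyloxy)-6-[(tert-butyldimethylsilyl)oxy]-4-hydroxycyclohex-1-en-1-yl]methyl benzoate
Conditions: AcOH/H2O (4:1), THF, 0 °C → rt
Reagents that add atoms: water, O
Why: Kinetically controlled mild acid hydrolysis of a cyclic orthoester cis-fused to a six-membered ring is known to open toward the ester on the axial oxygen and the free equatorial hydroxyl, and since the bulky C4 silyloxy group should sit pseudoaxial (avoiding allylic 1,2-strain with the C3 substituent and a gauche contact with O5) the axial oxygen is O5, so the benzoate should end on O5 with the C6 hydroxyl free and no stereocentre touched.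

Step 11
Reactants: 14 [(3R,4S,5S,6S)-3-(acetyloxy)-5-(benzoyloxy)-6-[(tert-butyldimethylsilyl)oxy]-4-hydroxycyclohex-1-en-1-yl]methyl benzoate
Product: 15 [(3R,4S,5R,6S)-3-(acetyloxy)-5-(benzoyloxy)-4,6-dihydroxycyclohex-1-en-1-yl]methyl benzoate
Conditions: HF·pyridine, pyridine, THF, 0 °C → rt
Reagents that add atoms: none
Why: Fluoride-mediated desilylation with pyridine-buffered HF cleaves the secondary allylic TBS ether under weakly acidic conditions that avoid the base-promoted migration of the benzoate or acetate onto the neighbouring free hydroxyls, giving the target.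

**Compound list**

1 | 2-hydroxy-5-methoxybenzaldehyde | COc1ccc(O)c(C=O)c1 | starting material
2 | 2-(hydroxymethyl)-4-methoxyphenol | COc1ccc(O)c(CO)c1 | intermediate
3 | 2-(hydroxymethyl)-4,4-dimethoxycyclohexa-2,5-dien-1-one | COC1(OC)C=CC(=O)C(CO)=C1 | intermediate
4 | benzoyl chloride | O=C(Cl)c1ccccc1 | starting material
5 | (3,3-dimethoxy-6-oxocyclohexa-1,4-dien-1-yl)methyl benzoate | COC1(OC)C=CC(=O)C(COC(=O)c2ccccc2)=C1 | intermediate
6 | [(6R)-6-hydroxy-3,3-dimethoxycyclohexa-1,4-dien-1-yl]methyl benzoate | COC1(OC)C=C(COC(=O)c2ccccc2)[C@H](O)C=C1 | intermediate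
7 | [(6R)-6-[(tert-butyldimethylsilyl)oxy]-3,3-dimethoxycyclohexa-1,4-dien-1-yl]methyl benzoate (key-step precursor) | COC1(OC)C=C(COC(=O)c2ccccc2)[C@H](O[Si](C)(C)C(C)(C)C)C=C1 | intermediate
8 | cyclic C5,C6 glycolate ester of hexavalent osmium (dioxo-osmium diolate of 9; formed in the flask, not isolated) | COC1(OC)C=C(COC(=O)c2ccccc2)[C@H](O[Si](C)(C)C(C)(C)C)[C@H]2O[Os](=O)(=O)O[C@@H]12 | intermediate
9 | [(4R,5S,6S)-6-[(tert-butyldimethylsilyl)oxy]-4,5-dihydroxy-3,3-dimethoxycyclohex-1-en-1-yl]methyl benzoate (key-step product) | COC1(OC)C=C(COC(=O)c2ccccc2)[C@H](O[Si](C)(C)C(C)(C)C)[C@@H](O)[C@H]1O | intermediate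
10 | [(4R,5S,6S)-6-[(tert-butyldimethylsilyl)oxy]-4,5-dihydroxy-3-oxocyclohex-1-en-1-yl]methyl benzoate | O=C1C=C(COC(=O)c2ccccc2)[C@H](O[Si](C)(C)C(C)(C)C)[C@@H](O)[C@H]1O | intermediate
11 | [(3R,4S,5S,6S)-6-[(tert-butyldimethylsilyl)oxy]-3,4,5-trihydroxycyclohex-1-en-1-yl]methyl benzoate | O[C@@H]1C=C(COC(=O)c2ccccc2)[C@H](O[Si](C)(C)C(C)(C)C)[C@@H](O)[C@H]1O | intermediate
12 | triol 11 with O5 and O6 bridged as a cyclic methyl orthobenzoate (2-methoxy-2-phenyl-1,3-dioxolane cis-fused at C5–C6, both epimers at the orthoester carbon), C1–OH free (formed in the flask, not isolated) | O[C@@H]1C=C(COC(=O)c2ccccc2)[C@H](O[Si](C)(C)C(C)(C)C)[C@H]2OC(OC)(c3ccccc3)O[C@@H]12 | intermediate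
13 | C1-acetate of 12 | CC(=O)O[C@@H]1C=C(COC(=O)c2ccccc2)[C@H](O[Si](C)(C)C(C)(C)C)[C@H]2OC(OC)(c3ccccc3)O[C@@H]12 | intermediate
14 | [(3R,4S,5S,6S)-3-(acetyloxy)-5-(benzoyloxy)-6-[(tert-butyldimethylsilyl)oxy]-4-hydroxycyclohex-1-en-1-yl]methyl benzoate | CC(=O)O[C@@H]1C=C(COC(=O)c2ccccc2)[C@H](O[Si](C)(C)C(C)(C)C)[C@@H](OC(=O)c2ccccc2)[C@H]1O | intermediate
15 | [(3R,4S,5R,6S)-3-(acetyloxy)-5-(benzoyloxy)-4,6-dihydroxycyclohex-1-en-1-yl]methyl benzoate | CC(=O)O[C@@H]1C=C(COC(=O)c2ccccc2)[C@H](O)[C@@H](OC(=O)c2ccccc2)[C@H]1O | target

**Step count**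

Total: 11 steps. Longest linear sequence: 11 steps (1 → 15); benzoyl chloride 4 enters in step 3.

**Steps most likely to fail, with fallbacks**

Step 4. The oxazaborolidine may not discriminate well between the two vinyl flanks of the dienone, which differ only by the C3 substituent, giving low enantiomeric purity at C4. The dienol ketal may also lose methanol and aromatise on contact with boron Lewis acids or during work-up. The fallback sets out from 5 and comes back at 6. Racemic 1,2-reduction (NaBH4, CeCl3·7H2O, MeOH, −78 °C, NaHCO3 quench) should give the racemic dienol F1. Lipase-catalysed kinetic resolution (immobilised Candida antarctica lipase B, vinyl acetate, MTBE, trace Et3N, rt) is expected, by the usual empirical rule for secondary alcohols, to acylate the (R)-enantiomer to the (R)-acetate F2 and to leave the (S)-dienol F3, which MnO2 in CH2Cl2 would return to 5. Butanolysis of F2 with the same enzyme (n-BuOH, MTBE) should remove the acetate without touching the benzoate, a poor lipase substrate, and deliver 6. If the enzyme prefers the other enantiomer, the unreacted alcohol is 6 directly.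

Step 10. The orthoester may open in the unwanted direction, placing the benzoate on O6, if the reacting half-chair has O5 equatorial and not axial. The fallback sets out from 11 and comes back at 14, and it is stereochemically complementary: organotin-mediated acylation of a cis-diol on a six-membered ring goes to the equatorial oxygen, so it should succeed in exactly the conformational situation in which the orthoester opening fails. Triol 11 would be converted with 2,2-dimethoxypropane and PPTS in CH2Cl2 into the C5/C6 acetonide F4. Acetylation (Ac2O, pyridine, DMAP) would give the C1-acetate acetonide F5, and acetonide cleavage (AcOH/H2O 4:1, 45 °C) the C1-acetate C5,C6-diol F6. Catalytic Me2SnCl2 (5 mol%) with BzCl and iPr2NEt in THF at 0 °C would then monobenzoylate the equatorial O5 to give 14.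

Step 6. Osmylation may compete at the C2=C3 alkene or run on to a second dihydroxylation, and facial control by the silyloxy group may be incomplete. The fallback sets out from 7 and comes back at 9, and it removes C2=C3 from competition by conjugation. Methanolysis of the benzoate (K2CO3, MeOH, 0 °C) should give the C7 allylic alcohol F7, and MnO2 in CH2Cl2 the enal F8, whose C2=C3 bond is strongly deactivated toward the electrophilic oxidant. OsO4/NMO under the conditions of step 6 can then only attack C5=C6 anti to the silyloxy group, giving the enal diol F9. Luche reduction (NaBH4, CeCl3·7H2O, MeOH, −78 °C) would give the C7,C5,C6-triol F10, and selective benzoylation of its primary allylic hydroxyl (BzCl, 2,4,6-collidine, CH2Cl2, −40 °C) would give 9.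

**Further compounds**

F1 | step 4 | racemic (6-hydroxy-3,3-dimethoxycyclohexa-1,4-dien-1-yl)methyl benzoate | COC1(OC)C=C(COC(=O)c2ccccc2)C(O)C=C1
F2 | step 4 | [(6R)-6-(acetyloxy)-3,3-dimethoxycyclohexa-1,4-dien-1-yl]methyl benzoate | COC1(OC)C=C(COC(=O)c2ccccc2)[C@H](OC(C)=O)C=C1
F3 | step 4 | [(6S)-6-hydroxy-3,3-dimethoxycyclohexa-1,4-dien-1-yl]methyl benzoate | COC1(OC)C=C(COC(=O)c2ccccc2)[C@@H](O)C=C1
F4 | step 10 | C5,C6-O-isopropylidene derivative of triol 11, C1–OH free | O[C@@H]1C=C(COC(=O)c2ccccc2)[C@H](O[Si](C)(C)C(C)(C)C)[C@H]2OC(C)(C)O[C@@H]12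
F5 | step 10 | C1-acetate of acetonide F4 | CC(=O)O[C@@H]1C=C(COC(=O)c2ccccc2)[C@H](O[Si](C)(C)C(C)(C)C)[C@H]2OC(C)(C)O[C@@H]12
F6 | step 10 | C1-acetate of triol 11 with free C5 and C6 hydroxyls | CC(=O)O[C@@H]1C=C(COC(=O)c2ccccc2)[C@H](O[Si](C)(C)C(C)(C)C)[C@@H](O)[C@H]1O
F7 | step 6 | [(6R)-6-[(tert-butyldimethylsilyl)oxy]-3,3-dimethoxycyclohexa-1,4-dien-1-yl]methanol | COC1(OC)C=C(CO)[C@H](O[Si](C)(C)C(C)(C)C)C=C1
F8 | step 6 | (6R)-6-[(tert-butyldimethylsilyl)oxy]-3,3-dimethoxycyclohexa-1,4-diene-1-carbaldehyde | COC1(OC)C=C(C=O)[C@H](O[Si](C)(C)C(C)(C)C)C=C1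
F9 | step 6 | (4R,5S,6S)-6-[(tert-butyldimethylsilyl)oxy]-4,5-dihydroxy-3,3-dimethoxycyclohex-1-ene-1-carbaldehyde | COC1(OC)C=C(C=O)[C@H](O[Si](C)(C)C(C)(C)C)[C@@H](O)[C@H]1O
F10 | step 6 | C7-debenzoylated analogue of 9 (C7, C5 and C6 hydroxyls free) | COC1(OC)C=C(CO)[C@H](O[Si](C)(C)C(C)(C)C)[C@@H](O)[C@H]1O
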